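## Plan

Numbering: oxolane O1, C2 (aryl), C3 (bears C9H2–O–caffeoyl), C4 (bears the arylmethyl group), C5H2.
Cuts, in retrosynthetic order: the C9O–acyl ester bond, the benzylic O1–C2 ether bond, the C2–C3 aldol bond, the O–C5 bond of a γ-lactone whose carbonyl carbon is C9, and the two [2+2] ring bonds of a cyclobutanone (C9–CH2 and C4–CH2).
Enabling feature: once C2 and O1 are removed, C3 and C5 are two equivalent one-carbon branches on C4. Bridging them with C9 as C=O gives the carbocycle C9–C3–C4–C5, a cyclobutanone with a mirror plane through C9 and C4. C4 is prochiral there and becomes stereogenic when oxygen enters only one of the two C9–CH2 bonds.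
Forward order: cyclobutanone ring (eugenol alkene plus dichloroketene), ring expansion to the lactone ring, aldol with protected vanillin, reductive opening of the lactone, closure of the oxolane ring at O1–C2, esterification with protected caffeic acid, one global desilylation.
Stereochemistry: C4 comes from the chiral phosphoric acid in the Baeyer–Villiger step. C3 comes from enolate attack anti to the C4 arm (lactone-trans equals oxolane 3,4-cis). C2 comes from closure of a planar benzylic cation trans to the C3 arm. The E alkene comes with caffeic acid.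

Key step: step 4

Abbreviations: TBS = tert-butyldimethylsilyl; TBSO = tert-butyldimethylsilyloxy.
Assumption: the (R)-configured phosphoric acid is taken to deliver (S)-8, the same spatial sense as with 3-aryl substrates (the descriptor differs only through CIP ranking); if the rotation of 8 shows otherwise, the equally accessible (S)-acid is used.

## Route

Step 1
Reactants: 1 eugenol
Product: 2 O-TBS-eugenol (tert-butyl[2-methoxy-4-(prop-2-enyl)phenoxy]dimethylsilane)
Conditions: TBSCl, imidazole, DMF, rt
Reagents that add atoms: tert-butyldimethylsilyl chloride (TBSCl), CC(C)(C)[Si](C)(C)Cl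
Why: Imidazole-promoted O-silylation of a phenol masks the acidic OH, which would otherwise consume the ketene and later the amide base, as a group that a single fluoride treatment removes at the end.

Step 2
Reactants: 2 O-TBS-eugenol; 3 trichloroacetyl chloride
Product: 5 (±)-2,2-dichloro-3-[(4-TBSO-3-methoxyphenyl)methyl]cyclobutan-1-one, via dichloroketene 4 (not isolated)
Conditions: Zn–Cu couple, Et2O–DME, slow addition of 3, gentle reflux
Reagents that add atoms: none
Why: Zinc dechlorinates 3 to dichloroketene 4, which adds to the terminal alkene in a thermal [2+2] ketene–alkene cycloaddition with its carbonyl carbon bonding to the terminal CH2, while DME ties up ZnCl2; the new centre forms racemic and loses its stereogenic character in step 3.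

Step 3
Reactants: 5 (±)-dichlorocyclobutanone
Product: 6 3-[(4-TBSO-3-methoxyphenyl)methyl]cyclobutan-1-one
Conditions: Zn dust, AcOH, rt
Reagents that add atoms: none
Why: Reductive dehalogenation of an α,α-dichloroketone with zinc in acetic acid removes both chlorines, spares the ketone and the aryl silyl ether, and leaves an achiral ketone with a mirror plane through C=O and the substituted ring carbon.

Step 4
Reactants: 6 3-[(4-TBSO-3-methoxyphenyl)methyl]cyclobutan-1-one
Product: 8 (4S)-4-[(4-TBSO-3-methoxyphenyl)methyl]oxolan-2-one, via Criegee adduct 7 (not isolated)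
Conditions: (R)-3,3'-di(pyren-1-yl)-H8-BINOL hydrogen phosphate (10 mol %), 30% aq. H2O2 (1.5 equiv), CHCl3, −40 °C
Reagents that add atoms: hydrogen peroxide, OO
Why: This is an organocatalytic asymmetric Baeyer–Villiger oxidation, a reaction type established for prochiral 3-substituted cyclobutanones, in which the phosphoric acid binds the strained carbonyl group and H2O2 through its acidic OH and its P=O group, H2O2 adds to give Criegee adduct 7, and one ring CH2 migrates from carbon to oxygen with loss of water. The oxolan-2-one ring arises by ring expansion through this 1,2-shift (four-membered carbocycle to five-membered lactone, new O–C5 bond) and not by an end-to-end closure, and release of ring strain lets it run at −40 °C. The only new stereocentre, C4, is fixed by which CH2 migrates, since inside the hydrogen-bonded assembly the pyrenyl walls of the catalyst let only one of the two lie antiperiplanar to the O–O bond. The selectivity needed is therefore enantiotopic-group selectivity and comes from the catalyst alone because the substrate is mirror-symmetric, while regioselectivity is no issue (both candidates are CH2) and no bond at C4 is touched. Chemoselectivity is secured by the substrate, as the strained ketone is the only group that adds H2O2 under these conditions and the aryl silyl ether and the electron-rich arene stay inert to dilute peroxide in the cold. Because the aryl group is one CH2 away from the ring, induction should be harder to reach than with 3-aryl substrates, so the ee of 8 is to be checked by chiral HPLC before going on.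

Step 5
Reactants: 9 vanillin
Product: 10 O-TBS-vanillin (4-TBSO-3-methoxybenzaldehyde)
Conditions: TBSCl, imidazole, CH2Cl2, rt
Reagents that add atoms: tert-butyldimethylsilyl chloride (TBSCl), CC(C)(C)[Si](C)(C)Cl
Why: The same phenol O-silylation removes the proton that would quench the enolate in step 6 and gives both guaiacyl rings one common protecting group.

Step 6
Reactants: 8 (S)-lactone; 10 O-TBS-vanillin
Product: 12 (3R,4S)-3-[hydroxy(4-TBSO-3-methoxyphenyl)methyl]-4-[(4-TBSO-3-methoxyphenyl)methyl]oxolan-2-one (3,4-trans; both carbinol epimers), via lithium enolate 11 (not isolated)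
Conditions: LiHMDS, THF, −78 °C; then 10, −78 °C; AcOH quench at −78 °C
Reagents that add atoms: none
Why: In this aldol addition of a lactone lithium enolate, the C4 arylmethyl group shields one face of 11, so the aldehyde adds anti to it and sets C3 trans to C4; the carbinol carbon forms as an epimer mixture, which does not matter because step 8 planarises it.

Step 7
Reactants: 12 aldol lactone
Product: 13 (2S,3S)-2-[hydroxy(4-TBSO-3-methoxyphenyl)methyl]-3-[(4-TBSO-3-methoxyphenyl)methyl]butane-1,4-diol (both carbinol epimers)
Conditions: LiAlH4, THF, 0 °C; Na2SO4·10H2O quench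
Reagents that add atoms: none
Why: Hydride reduction of the lactone to the 1,4-diol turns C9 into CH2OH and frees the C5 hydroxyl without touching C3 or C4, and short contact at 0 °C with a neutral quench spares the aryl silyl ethers.

Step 8
Reactants: 13 triol
Product: 15 [(2R,3S,4S)-2-(4-TBSO-3-methoxyphenyl)-4-[(4-TBSO-3-methoxyphenyl)methyl]oxolan-3-yl]methanol, via benzylic cation 14 (not isolated)
Conditions: camphorsulfonic acid (10 mol %), CH2Cl2, 0 °C; Et3N quench once 13 is consumed
Reagents that add atoms: none
Why: In this acid-catalysed SN1 cycloetherification, both carbinol epimers lose water to the same planar p-silyloxy-stabilised cation 14, and the C5 hydroxyl closes the five-membered ring (5-exo-trig on the quinoid form, whereas the C9 hydroxyl could only form an oxetane) on the face that places the aryl group trans to the C3 CH2OH arm; because the benzylic ether can re-ionise, this 2R isomer should be favoured kinetically and thermodynamically.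

Step 9
Reactants: 16 caffeic acid
Product: 18 (E)-3-[3,4-bis(TBSO)phenyl]prop-2-enoic acid, via tris-TBS silyl ester 17 (not isolated)
Conditions: TBSCl (3.3 equiv), imidazole, DMF, rt; then AcOH–THF–H2O, rt
Reagents that add atoms: tert-butyldimethylsilyl chloride (TBSCl), CC(C)(C)[Si](C)(C)Cl
Why: Exhaustive silylation followed by selective hydrolysis of the far more labile silyl ester in aqueous acetic acid, to which aryl TBS ethers are stable, frees the acid and leaves the E alkene unchanged.

Step 10
Reactants: 15 oxolane alcohol; 18 bis-TBS caffeic acid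
Product: 19 [(2R,3S,4S)-2-(4-TBSO-3-methoxyphenyl)-4-[(4-TBSO-3-methoxyphenyl)methyl]oxolan-3-yl]methyl (E)-3-[3,4-bis(TBSO)phenyl]prop-2-enoate
Conditions: DCC, DMAP (cat.), CH2Cl2, 0 °C to rt
Reagents that add atoms: none
Why: Steglich esterification acylates the only free hydroxyl group of 15 under near-neutral conditions that neither ionise the benzylic ether nor isomerise the E alkene.

Step 11
Reactants: 19 tetrasilyl ester
Product: 20 [(2R,3S,4S)-2-(4-hydroxy-3-methoxyphenyl)-4-[(4-hydroxy-3-methoxyphenyl)methyl]oxolan-3-yl]methyl (E)-3-(3,4-dihydroxyphenyl)prop-2-enoate (target)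
Conditions: TBAF, AcOH (1:1), THF, 0 °C, under argon
Reagents that add atoms: none
Why: Fluoride cleaves all four aryl silyl ethers, and the acetic acid buffer keeps the freed phenols and the catechol protonated, so the ester should not be attacked, the catechol should not be oxidised, and no stereocentre is touched.

## Compound list

1 | eugenol (4-allyl-2-methoxyphenol) | C=CCc1ccc(O)c(OC)c1 | starting material
2 | O-TBS-eugenol, tert-butyl[2-methoxy-4-(prop-2-enyl)phenoxy]dimethylsilane | C=CCc1ccc(O[Si](C)(C)C(C)(C)C)c(OC)c1 | intermediate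
3 | trichloroacetyl chloride | ClC(=O)C(Cl)(Cl)Cl | starting material
4 | dichloroketene | ClC(Cl)=C=O | intermediate
5 | (±)-2,2-dichloro-3-[(4-tert-butyldimethylsilyloxy-3-methoxyphenyl)methyl]cyclobutan-1-one (racemic) | COc1cc(CC2CC(=O)C2(Cl)Cl)ccc1O[Si](C)(C)C(C)(C)C | intermediate
6 | 3-[(4-tert-butyldimethylsilyloxy-3-methoxyphenyl)methyl]cyclobutan-1-one (achiral, prochiral) | COc1cc(CC2CC(=O)C2)ccc1O[Si](C)(C)C(C)(C)C | intermediate
7 | Criegee adduct, 1-hydroperoxy-3-[(4-tert-butyldimethylsilyloxy-3-methoxyphenyl)methyl]cyclobutan-1-ol | COc1cc(CC2CC(O)(OO)C2)ccc1O[Si](C)(C)C(C)(C)C | intermediate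
8 | (4S)-4-[(4-tert-butyldimethylsilyloxy-3-methoxyphenyl)methyl]oxolan-2-one | COc1cc(C[C@@H]2COC(=O)C2)ccc1O[Si](C)(C)C(C)(C)C | intermediate
9 | vanillin | COc1cc(C=O)ccc1O | starting material
10 | O-TBS-vanillin, 4-(tert-butyldimethylsilyloxy)-3-methoxybenzaldehyde | COc1cc(C=O)ccc1O[Si](C)(C)C(C)(C)C | intermediate
11 | lithium enolate of 8 | COc1cc(C[C@@H]2COC([O-])=C2)ccc1O[Si](C)(C)C(C)(C)C.[Li+] | intermediate
12 | (3R,4S)-3-[hydroxy(4-tert-butyldimethylsilyloxy-3-methoxyphenyl)methyl]-4-[(4-tert-butyldimethylsilyloxy-3-methoxyphenyl)methyl]oxolan-2-one, 3,4-trans, both epimers at the carbinol carbon | COc1cc(C[C@@H]2COC(=O)[C@H]2C(O)c3ccc(O[Si](C)(C)C(C)(C)C)c(OC)c3)ccc1O[Si](C)(C)C(C)(C)C | intermediate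
13 | (2S,3S)-2-[hydroxy(4-tert-butyldimethylsilyloxy-3-methoxyphenyl)methyl]-3-[(4-tert-butyldimethylsilyloxy-3-methoxyphenyl)methyl]butane-1,4-diol, both epimers at the carbinol carbon | COc1cc(C[C@H](CO)[C@@H](CO)C(O)c2ccc(O[Si](C)(C)C(C)(C)C)c(OC)c2)ccc1O[Si](C)(C)C(C)(C)C | intermediate
14 | benzylic cation formed from 13 by loss of water at the carbinol carbon | COc1cc(C[C@H](CO)[C@@H](CO)[CH+]c2ccc(O[Si](C)(C)C(C)(C)C)c(OC)c2)ccc1O[Si](C)(C)C(C)(C)C | intermediate
15 | [(2R,3S,4S)-2-(4-tert-butyldimethylsilyloxy-3-methoxyphenyl)-4-[(4-tert-butyldimethylsilyloxy-3-methoxyphenyl)methyl]oxolan-3-yl]methanol (2,3-trans, 3,4-cis) | COc1cc(C[C@@H]2CO[C@@H](c3ccc(O[Si](C)(C)C(C)(C)C)c(OC)c3)[C@@H]2CO)ccc1O[Si](C)(C)C(C)(C)C | intermediate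
16 | caffeic acid, (E)-3-(3,4-dihydroxyphenyl)prop-2-enoic acid | OC(=O)/C=C/c1ccc(O)c(O)c1 | starting material
17 | tert-butyldimethylsilyl (E)-3-[3,4-bis(tert-butyldimethylsilyloxy)phenyl]prop-2-enoate | CC(C)(C)[Si](C)(C)OC(=O)/C=C/c1ccc(O[Si](C)(C)C(C)(C)C)c(O[Si](C)(C)C(C)(C)C)c1 | intermediate
18 | (E)-3-[3,4-bis(tert-butyldimethylsilyloxy)phenyl]prop-2-enoic acid | OC(=O)/C=C/c1ccc(O[Si](C)(C)C(C)(C)C)c(O[Si](C)(C)C(C)(C)C)c1 | intermediate
19 | [(2R,3S,4S)-2-(4-tert-butyldimethylsilyloxy-3-methoxyphenyl)-4-[(4-tert-butyldimethylsilyloxy-3-methoxyphenyl)methyl]oxolan-3-yl]methyl (E)-3-[3,4-bis(tert-butyldimethylsilyloxy)phenyl]prop-2-enoate | COc1cc(C[C@@H]2CO[C@@H](c3ccc(O[Si](C)(C)C(C)(C)C)c(OC)c3)[C@@H]2COC(=O)/C=C/c2ccc(O[Si](C)(C)C(C)(C)C)c(O[Si](C)(C)C(C)(C)C)c2)ccc1O[Si](C)(C)C(C)(C)C | intermediate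
20 | [(2R,3S,4S)-2-(4-hydroxy-3-methoxyphenyl)-4-[(4-hydroxy-3-methoxyphenyl)methyl]oxolan-3-yl]methyl (E)-3-(3,4-dihydroxyphenyl)prop-2-enoate | COc1cc(C[C@@H]2CO[C@@H](c3ccc(O)c(OC)c3)[C@@H]2COC(=O)/C=C/c2ccc(O)c(O)c2)ccc1O | target

## Step count and risks

Total step count: 11.
Longest linear sequence: 9 steps (1, 2, 3, 4, 6, 7, 8, 10, 11).

**Step 4.**
- What may go wrong: the catalyst may not tell the two enantiotopic ring CH2 groups apart well enough, because the aryl group sits one CH2 away from the ring. Uncatalysed oxidation by H2O2 may dilute the induction further.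
- Fallback (sets out from 2, comes back at 8): C4 is created by an enantioselective carbenoid C–H insertion instead of a ring expansion. Hydroboration of 2 with 9-BBN in THF gives the B-alkyl-9-borabicyclo[3.3.1]nonane F1. NaBO3·4H2O oxidises it in the same flask to 3-(4-TBSO-3-methoxyphenyl)propan-1-ol F2. Bromoacetyl bromide and NaHCO3 in MeCN give the bromoacetate F3, and N,N'-ditosylhydrazine with DBU converts it into the diazoacetate F4. Slow addition of F4 to Rh2(4S-MPPIM)4 (MPPIM = methyl 1-(3-phenylpropanoyl)-2-oxoimidazolidine-4-carboxylate) in refluxing CH2Cl2 should insert the carbenoid into the C–H bond β to the ester oxygen and close lactone 8. This is a known entry to β-arylmethyl-γ-butyrolactones, and the ligand antipode is chosen for the S product.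

**Step 8.**
- What may go wrong: the electron-rich pendant arene may capture the cation in place of the C5 hydroxyl, closing a six-membered carbocycle. The product ether may re-ionise on prolonged acid contact, and facial selectivity at C2 may be incomplete.
- Fallback (sets out from 13, comes back at 20): the silyl groups are removed first, so the ring closes through a neutral quinone methide at much lower acidity, and the ester is then made without phenol protection. TBAF/AcOH in THF converts 13 into the free-phenol triol F5. In aqueous THF with a trace of HCl at rt, the para-hydroxyl expels water to give the p-quinone methide F6, which is too weak an electrophile for the arene. The C5 hydroxyl adds to it reversibly in a 1,6-addition to give (2R,3S,4S)-lariciresinol F7. A chemoselective Mitsunobu esterification of F7 with unprotected caffeic acid 16 (PPh3, DIAD, THF, 0 °C to rt) then gives 20 directly. Only the carboxylic acid protonates the betaine and only the aliphatic primary hydroxyl is activated.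

**Step 7.**
- What may go wrong: the metal alkoxide of the carbinol may undergo retro-aldol fragmentation before the lactone is reduced. Hydride or alkoxide may attack the aryl silyl ethers, causing loss or migration of TBS.
- Fallback (sets out from 12, comes back at 15): the carbinol is capped before reduction and a non-basic hydride is used. TESOTf and 2,6-lutidine in CH2Cl2 at −78 °C give the triethylsilyl ether F8. Excess DIBAL-H in CH2Cl2 (−78 to 0 °C) reduces the lactone to the diol F9. Camphorsulfonic acid in CH2Cl2 at 0 °C then ionises the benzylic silyl ether as the leaving group, and the C5 hydroxyl closes the ring to 15 as in step 8, so triol 13 is bypassed.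

## Further compounds

F1 | step 4 | 9-[3-(4-tert-butyldimethylsilyloxy-3-methoxyphenyl)propyl]-9-borabicyclo[3.3.1]nonane | COc1cc(CCCB2C3CCCC2CCC3)ccc1O[Si](C)(C)C(C)(C)C
F2 | step 4 | 3-(4-tert-butyldimethylsilyloxy-3-methoxyphenyl)propan-1-ol | COc1cc(CCCO)ccc1O[Si](C)(C)C(C)(C)C
F3 | step 4 | 3-(4-tert-butyldimethylsilyloxy-3-methoxyphenyl)propyl bromoacetate | COc1cc(CCCOC(=O)CBr)ccc1O[Si](C)(C)C(C)(C)C
F4 | step 4 | 3-(4-tert-butyldimethylsilyloxy-3-methoxyphenyl)propyl diazoacetate | COc1cc(CCCOC(=O)C=[N+]=[N-])ccc1O[Si](C)(C)C(C)(C)C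
F5 | step 8 | (2S,3S)-2-[hydroxy(4-hydroxy-3-methoxyphenyl)methyl]-3-[(4-hydroxy-3-methoxyphenyl)methyl]butane-1,4-diol, both carbinol epimers | COc1cc(C[C@H](CO)[C@@H](CO)C(O)c2ccc(O)c(OC)c2)ccc1O
F6 | step 8 | p-quinone methide formed from F5 by loss of water (C3 and C4 unchanged) | COc1cc(C[C@H](CO)[C@@H](CO)C=C2C=CC(=O)C(OC)=C2)ccc1O
F7 | step 8 | (2R,3S,4S)-lariciresinol, 4-[[(3S,4S,5R)-5-(4-hydroxy-3-methoxyphenyl)-4-(hydroxymethyl)oxolan-3-yl]methyl]-2-methoxyphenol | COc1cc(C[C@@H]2CO[C@@H](c3ccc(O)c(OC)c3)[C@@H]2CO)ccc1O
F8 | step 7 | (3R,4S)-3-[(triethylsilyloxy)(4-tert-butyldimethylsilyloxy-3-methoxyphenyl)methyl]-4-[(4-tert-butyldimethylsilyloxy-3-methoxyphenyl)methyl]oxolan-2-one, both epimers at the silyloxy carbon | COc1cc(C[C@@H]2COC(=O)[C@H]2C(O[Si](CC)(CC)CC)c3ccc(O[Si](C)(C)C(C)(C)C)c(OC)c3)ccc1O[Si](C)(C)C(C)(C)C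
F9 | step 7 | (2S,3S)-2-[(triethylsilyloxy)(4-tert-butyldimethylsilyloxy-3-methoxyphenyl)methyl]-3-[(4-tert-butyldimethylsilyloxy-3-methoxyphenyl)methyl]butane-1,4-diol, both epimers at the silyloxy carbon | COc1cc(C[C@H](CO)[C@@H](CO)C(O[Si](CC)(CC)CC)c2ccc(O[Si](C)(C)C(C)(C)C)c(OC)c2)ccc1O[Si](C)(C)C(C)(C)C
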